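## Retrosynthetic overview

- The target is reached from its 4'-O-triisopropylsilyl, side-chain O-triethylsilyl ether **23** by buffered HF desilylation.
- The strategy rests on ring A (C4a, C5, C6, C7, C8, C8a): its 5-OMe, 7-OH and C8 side chain match a 1,1-dimethoxy-3-silyloxy diene carrying the chain on its terminus, and C4a/C8a are the C5=C6 carbons of a ring C 2,3-dihydro-4H-pyran-4-one. Ring A is therefore cut at C4a–C5 and C8–C8a ([4+2], then aromatisation) into pyranone **19** and diene **12**.
- C5 of the pyranone carries a phenylsulfinyl group rather than a halogen. In the cis-fused adduct the hydrogen on C8a is cis to the C4a substituent and not acidic, so the group must leave by thermal syn-elimination; this also keeps base away from the O1–C2 bond.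
- **19** comes from 4-hydroxy-2-methoxybenzaldehyde by an asymmetric hetero-Diels–Alder reaction (ring C, sets C2), sulfenylation and S-oxidation. **12** comes from (R)-limonene oxide (side-chain stereocentre from the chiral pool) by periodate cleavage, one-carbon homologation, MeMgBr addition, acylation of 1,1-dimethoxyethene and enol silylation.
- Ring order: ring B (bought), ring C (step 10), ring A (step 13).

Key step: step 13

Assumption 1: (+)-limonene oxide is used as the commercial cis/trans mixture; both epoxide isomers should converge on the same keto aldehyde.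
Assumption 2: (S)-BINOL is taken to give the (S)-pyranone in step 10, by analogy with the facial sense of this titanium catalyst in additions to aryl aldehydes; if a check of the product shows the opposite sense, (R)-BINOL is used.

## Route

Step 1
Reactants: 1 (4R)-limonene 1,2-oxide
Product: 2 (3R)-6-oxo-3-(prop-1-en-2-yl)heptanal
Conditions: H5IO6 (1.1 equiv), THF/H2O, 0 °C → rt
Reagents that add atoms: water, O
Why: Acid-mediated opening of the epoxide to the 1,2-diol and periodate glycol cleavage in one pot should cut only the C1–C2 bond and leave the isopropenyl group and the chiral-pool stereocentre untouched.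

Step 2
Reactants: 2 (3R)-6-oxo-3-(prop-1-en-2-yl)heptanal
Product: 3 (5R)-8-methoxy-5-(prop-1-en-2-yl)oct-7-en-2-one (E/Z mixture)
Conditions: Ph3P(CH2OMe)Cl, KN(SiMe3)2, THF, 0 °C; then 2, −78 → 0 °C
Reagents that add atoms: (methoxymethyl)triphenylphosphonium chloride, COC[P+](c1ccccc1)(c1ccccc1)c1ccccc1.[Cl-]
Why: Wittig methoxymethylenation is much faster at the aldehyde than at the methyl ketone at low temperature, so the one-carbon homologation should occur at the aldehyde only, and the E/Z mixture is of no consequence.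

Step 3
Reactants: 3 (5R)-8-methoxy-5-(prop-1-en-2-yl)oct-7-en-2-one
Product: 4 (5R)-8-methoxy-2-methyl-5-(prop-1-en-2-yl)oct-7-en-2-ol (E/Z mixture)
Conditions: MeMgBr (1.5 equiv), THF, −78 → 0 °C; aq. NH4Cl
Reagents that add atoms: methylmagnesium bromide, C[Mg]Br
Why: Grignard addition to the methyl ketone gives the tertiary alcohol of the side chain while the enol ether is inert to the reagent.

Step 4
Reactants: 4 (5R)-8-methoxy-2-methyl-5-(prop-1-en-2-yl)oct-7-en-2-ol
Product: 5 (4R)-7-hydroxy-7-methyl-4-(prop-1-en-2-yl)octanal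
Conditions: 1 M aq. HCl, THF, 0 °C → rt
Reagents that add atoms: water, O
Why: Mild acid hydrolysis of the methyl enol ether unmasks the homologated aldehyde, and dilute acid at low temperature should neither hydrate the isopropenyl group nor ionise the tertiary alcohol.

Step 5
Reactants: 5 (4R)-7-hydroxy-7-methyl-4-(prop-1-en-2-yl)octanal
Product: 6 (4R)-7-hydroxy-7-methyl-4-(prop-1-en-2-yl)octanoic acid
Conditions: NaClO2, NaH2PO4, 2-methylbut-2-ene, t-BuOH/H2O, 0 °C → rt
Reagents that add atoms: sodium chlorite, [Na+].[O-]Cl=O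
Why: Pinnick oxidation converts the aldehyde to the acid, with 2-methylbut-2-ene trapping the hypochlorite so that the isopropenyl group survives.

Step 6
Reactants: 6 (4R)-7-hydroxy-7-methyl-4-(prop-1-en-2-yl)octanoic acid
Product: 8 (4R)-7-methyl-4-(prop-1-en-2-yl)-7-(triethylsilyloxy)octanoic acid, via bis-silylated ester 7 (not isolated)
Conditions: TESOTf (2.4 equiv), 2,6-lutidine, CH2Cl2, −78 → 0 °C; then H2O/THF, rt
Reagents that add atoms: triethylsilyl trifluoromethanesulfonate, CC[Si](CC)(CC)OS(=O)(=O)C(F)(F)F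
Why: Silyl triflate silylation protects the hindered tertiary alcohol, and the silyl ester formed at the same time is hydrolysed by water on work-up whereas the tertiary silyl ether is not.

Step 7
Reactants: 8 (4R)-7-methyl-4-(prop-1-en-2-yl)-7-(triethylsilyloxy)octanoic acid; 9 1,1-dimethoxyethene
Product: 11 (6R)-1,1-dimethoxy-9-methyl-6-(prop-1-en-2-yl)-9-(triethylsilyloxy)dec-1-en-3-one, via acid chloride 10 (not isolated)
Conditions: 1-chloro-N,N,2-trimethylprop-1-en-1-amine, CH2Cl2, 0 °C → rt; then 9 (2.5 equiv), Et3N, Et2O, 0 °C → rt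
Reagents that add atoms: none
Why: The Ghosez reagent forms the acid chloride under neutral conditions that spare the silyl ether, and C-acylation of the nucleophilic ketene acetal with loss of HCl (the classical acylketene acetal synthesis) should give the vinylogous carbonate, which is used without chromatography on acidic silica.

Step 8
Reactants: 11 (6R)-1,1-dimethoxy-9-methyl-6-(prop-1-en-2-yl)-9-(triethylsilyloxy)dec-1-en-3-one
Product: 12 (3Z,6R)-1,1-dimethoxy-9-methyl-6-(prop-1-en-2-yl)-9-(triethylsilyloxy)-3-(trimethylsilyloxy)deca-1,3-diene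
Conditions: TMSOTf, Et3N, Et2O, 0 °C; pentane extraction, used crude
Reagents that add atoms: trimethylsilyl trifluoromethanesulfonate, C[Si](C)(C)OS(=O)(=O)C(F)(F)F
Why: Soft enolisation (silyl triflate and amine) silylates the carbonyl oxygen and removes a proton from the only enolisable position, giving the 2-silyloxy diene mainly as the (3Z) isomer, and the geometry affects only the rate of step 13 because this carbon becomes aromatic C8.

Step 9
Reactants: 13 4-hydroxy-2-methoxybenzaldehyde
Product: 14 2-methoxy-4-(triisopropylsilyloxy)benzaldehyde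
Conditions: TIPSCl, imidazole, DMF, rt
Reagents that add atoms: chlorotriisopropylsilane, CC(C)[Si](Cl)(C(C)C)C(C)C
Why: Standard silylation of the phenol gives a bulky aryl silyl ether that should tolerate the Lewis acid, TFA, sulfenyl chloride and peracid of the following steps and falls to fluoride at the end.

Step 10
Reactants: 14 2-methoxy-4-(triisopropylsilyloxy)benzaldehyde; 15 (E)-1-methoxy-3-(trimethylsilyloxy)buta-1,3-diene (Danishefsky's diene)
Product: 17 (2S)-2-[2-methoxy-4-(triisopropylsilyloxy)phenyl]-2,3-dihydro-4H-pyran-4-one, via silylated aldol adduct 16 (not isolated)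
Conditions: (S)-BINOL (20 mol %), Ti(OiPr)4 (20 mol %), 4 Å MS, Et2O, −20 °C; then TFA, CH2Cl2, 0 °C
Reagents that add atoms: none
Why: Titanium–BINOL-catalysed Mukaiyama aldol addition of the siloxydiene followed by acid-induced cyclisation with loss of methanol (a formal hetero-Diels–Alder reaction) builds ring C, and the chiral titanium complex differentiates the aldehyde faces and so sets C2 as (S).

Step 11
Reactants: 17 (2S)-2-[2-methoxy-4-(triisopropylsilyloxy)phenyl]-2,3-dihydro-4H-pyran-4-one
Product: 18 (2S)-2-[2-methoxy-4-(triisopropylsilyloxy)phenyl]-5-(phenylsulfanyl)-2,3-dihydro-4H-pyran-4-one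
Conditions: PhSCl (1.05 equiv), CH2Cl2, −78 °C; then Et3N, −78 → 0 °C
Reagents that add atoms: benzenesulfenyl chloride, ClSc1ccccc1
Why: Electrophilic sulfenylation of the enol ether carbon C5 of the vinylogous ester followed by base-induced loss of HCl is the sulfur counterpart of the usual α-halogenation and α-selenenylation of β-alkoxy enones, and the enol ether should react far faster than the aryl ring at −78 °C.

Step 12
Reactants: 18 (2S)-2-[2-methoxy-4-(triisopropylsilyloxy)phenyl]-5-(phenylsulfanyl)-2,3-dihydro-4H-pyran-4-one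
Product: 19 (2S)-2-[2-methoxy-4-(triisopropylsilyloxy)phenyl]-5-(phenylsulfinyl)-2,3-dihydro-4H-pyran-4-one (both sulfur epimers)
Conditions: mCPBA (1.0 equiv), CH2Cl2, −78 → −30 °C
Reagents that add atoms: 3-chloroperbenzoic acid, O=C(OO)c1cccc(Cl)c1
Why: Peracid oxidation of the sulfide to the sulfoxide is much faster than epoxidation of the electron-poor C5=C6 bond with one equivalent of oxidant at low temperature, and the sulfur configuration is irrelevant because the group is expelled in step 13.

Step 13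
Reactants: 19 (2S)-2-[2-methoxy-4-(triisopropylsilyloxy)phenyl]-5-(phenylsulfinyl)-2,3-dihydro-4H-pyran-4-one; 12 (3Z,6R)-1,1-dimethoxy-9-methyl-6-(prop-1-en-2-yl)-9-(triethylsilyloxy)-3-(trimethylsilyloxy)deca-1,3-diene
Product: 23 (2S)-7-hydroxy-5-methoxy-2-[2-methoxy-4-(triisopropylsilyloxy)phenyl]-8-[(2R)-5-methyl-2-(prop-1-en-2-yl)-5-(triethylsilyloxy)hexyl]-2,3-dihydro-4H-chromen-4-one, via cis-fused cycloadduct 20 (not isolated), via dienyl ketal 21 (not isolated), via aryl trimethylsilyl ether 22 (not isolated)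
Conditions: 12 (2 equiv), PhMe (1 M), 70 °C; then MeOH, PPTS (cat.), 0 °C
Reagents that add atoms: none
Why: Proposed new method: the terminal carbon of the diene (future C8), the nucleophilic end of a vinylogous ketene acetal, attacks C6 of the pyranone (future C8a), which is β to both the ketone and the sulfinyl group, and the ketene acetal carbon (future C5) closes onto C5 of the pyranone (future C4a) in an asynchronous intermolecular [4+2] cycloaddition that forms the six-membered carbocycle of ring A suprafacially, that is cis-fused. The closest known reactions are the tandem Diels–Alder/sulfoxide elimination of 2-sulfinyl enones and sulfinylquinones and the cycloaddition–aromatisation of 1,1-dialkoxy-3-silyloxy dienes with haloquinones; new is a β-alkoxy enone (dihydropyranone) as the two-carbon partner. In adduct 20 the sulfinyl group on C4a and the hydrogen on C8a are cis, so benzenesulfenic acid should be lost by thermal syn-elimination at the reaction temperature to give the C4a=C8a bond (21), after which 1,4-loss of methanol (OMe from C5, H from C8) aromatises ring A and methanolysis removes the trimethylsilyl group from O7. The stereocentres created at C4a, C8 and C8a are destroyed again, so no stereocontrol is needed, while C2 and the side-chain centre are not involved and no base or Lewis acid is present that could open the O1–C2 bond. The selectivity needed is the regiochemistry (C8 to C8a, C5 to C4a), which the polarisation of both partners dictates, and the placement of 5-OMe, 7-OH and the C8 chain, which the diene fixes, so that no C6/C8 or 5-O/7-O differentiation arises.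

Step 14
Reactants: 23 (2S)-7-hydroxy-5-methoxy-2-[2-methoxy-4-(triisopropylsilyloxy)phenyl]-8-[(2R)-5-methyl-2-(prop-1-en-2-yl)-5-(triethylsilyloxy)hexyl]-2,3-dihydro-4H-chromen-4-one
Product: 24 (2S)-7-hydroxy-8-[(2R)-5-hydroxy-5-methyl-2-(prop-1-en-2-yl)hexyl]-2-(4-hydroxy-2-methoxyphenyl)-5-methoxy-2,3-dihydro-4H-chromen-4-one
Conditions: HF·pyridine, pyridine, THF, 0 °C → rt
Reagents that add atoms: none
Why: Buffered HF·pyridine cleaves the aryl triisopropylsilyl and the tertiary triethylsilyl ether without the base that would open the flavanone to the chalcone (and racemise C2) and without the strong acid that would cyclise the isopropenyl group onto the 7-hydroxyl.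

## Compound list

1 | (4R)-limonene 1,2-oxide, (+)-limonene oxide, cis/trans mixture | C=C(C)[C@@H]1CCC2(C)OC2C1 | starting material
2 | (3R)-6-oxo-3-(prop-1-en-2-yl)heptanal | CC(=O)CC[C@H](CC=O)C(C)=C | intermediate
3 | (5R)-8-methoxy-5-(prop-1-en-2-yl)oct-7-en-2-one (E/Z) | CC(=O)CC[C@H](CC=COC)C(C)=C | intermediate
4 | (5R)-8-methoxy-2-methyl-5-(prop-1-en-2-yl)oct-7-en-2-ol (E/Z) | CC(C)(O)CC[C@H](CC=COC)C(C)=C | intermediate
5 | (4R)-7-hydroxy-7-methyl-4-(prop-1-en-2-yl)octanal | CC(C)(O)CC[C@H](CCC=O)C(C)=C | intermediate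
6 | (4R)-7-hydroxy-7-methyl-4-(prop-1-en-2-yl)octanoic acid | CC(C)(O)CC[C@H](CCC(=O)O)C(C)=C | intermediate
7 | triethylsilyl (4R)-7-methyl-4-(prop-1-en-2-yl)-7-(triethylsilyloxy)octanoate | CC[Si](CC)(CC)OC(C)(C)CC[C@H](CCC(=O)O[Si](CC)(CC)CC)C(C)=C | intermediate
8 | (4R)-7-methyl-4-(prop-1-en-2-yl)-7-(triethylsilyloxy)octanoic acid | CC[Si](CC)(CC)OC(C)(C)CC[C@H](CCC(=O)O)C(C)=C | intermediate
9 | 1,1-dimethoxyethene | C=C(OC)OC | starting material
10 | (4R)-7-methyl-4-(prop-1-en-2-yl)-7-(triethylsilyloxy)octanoyl chloride | CC[Si](CC)(CC)OC(C)(C)CC[C@H](CCC(=O)Cl)C(C)=C | intermediate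
11 | (6R)-1,1-dimethoxy-9-methyl-6-(prop-1-en-2-yl)-9-(triethylsilyloxy)dec-1-en-3-one | CC[Si](CC)(CC)OC(C)(C)CC[C@H](CCC(=O)C=C(OC)OC)C(C)=C | intermediate
12 | (3Z,6R)-1,1-dimethoxy-9-methyl-6-(prop-1-en-2-yl)-9-(triethylsilyloxy)-3-(trimethylsilyloxy)deca-1,3-diene | CC[Si](CC)(CC)OC(C)(C)CC[C@H](C/C=C(O[Si](C)(C)C)/C=C(OC)OC)C(C)=C | intermediate
13 | 4-hydroxy-2-methoxybenzaldehyde | COc1cc(O)ccc1C=O | starting material
14 | 2-methoxy-4-(triisopropylsilyloxy)benzaldehyde | COc1cc(O[Si](C(C)C)(C(C)C)C(C)C)ccc1C=O | intermediate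
15 | (E)-1-methoxy-3-(trimethylsilyloxy)buta-1,3-diene | CO/C=C/C(=C)O[Si](C)(C)C | starting material
16 | (1E,5S)-1-methoxy-5-[2-methoxy-4-(triisopropylsilyloxy)phenyl]-5-(trimethylsilyloxy)pent-1-en-3-one | CO/C=C/C(=O)C[C@H](O[Si](C)(C)C)c1ccc(O[Si](C(C)C)(C(C)C)C(C)C)cc1OC | intermediate
17 | (2S)-2-[2-methoxy-4-(triisopropylsilyloxy)phenyl]-2,3-dihydro-4H-pyran-4-one | O=C1C=CO[C@H](c2ccc(O[Si](C(C)C)(C(C)C)C(C)C)cc2OC)C1 | intermediate
18 | (2S)-2-[2-methoxy-4-(triisopropylsilyloxy)phenyl]-5-(phenylsulfanyl)-2,3-dihydro-4H-pyran-4-one | O=C1C(Sc2ccccc2)=CO[C@H](c2ccc(O[Si](C(C)C)(C(C)C)C(C)C)cc2OC)C1 | intermediate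
19 | (2S)-2-[2-methoxy-4-(triisopropylsilyloxy)phenyl]-5-(phenylsulfinyl)-2,3-dihydro-4H-pyran-4-one, sulfur epimers | O=C1C(S(=O)c2ccccc2)=CO[C@H](c2ccc(O[Si](C(C)C)(C(C)C)C(C)C)cc2OC)C1 | intermediate
20 | (2S)-5,5-dimethoxy-2-[2-methoxy-4-(triisopropylsilyloxy)phenyl]-8-[(2R)-5-methyl-2-(prop-1-en-2-yl)-5-(triethylsilyloxy)hexyl]-4a-(phenylsulfinyl)-7-(trimethylsilyloxy)-2,3,4a,5,8,8a-hexahydro-4H-chromen-4-one, cis-fused, isomer mixture at C4a, C8, C8a and S | C=C(C)[C@H](CCC(C)(C)O[Si](CC)(CC)CC)CC1C(O[Si](C)(C)C)=CC(OC)(OC)C2(S(=O)c3ccccc3)C1O[C@H](c1ccc(O[Si](C(C)C)(C(C)C)C(C)C)cc1OC)CC2=O | intermediate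
21 | (2S)-5,5-dimethoxy-2-[2-methoxy-4-(triisopropylsilyloxy)phenyl]-8-[(2R)-5-methyl-2-(prop-1-en-2-yl)-5-(triethylsilyloxy)hexyl]-7-(trimethylsilyloxy)-2,3,5,8-tetrahydro-4H-chromen-4-one | C=C(C)[C@H](CCC(C)(C)O[Si](CC)(CC)CC)CC1C(O[Si](C)(C)C)=CC(OC)(OC)C2=C1O[C@H](c1ccc(O[Si](C(C)C)(C(C)C)C(C)C)cc1OC)CC2=O | intermediate
22 | (2S)-5-methoxy-2-[2-methoxy-4-(triisopropylsilyloxy)phenyl]-8-[(2R)-5-methyl-2-(prop-1-en-2-yl)-5-(triethylsilyloxy)hexyl]-7-(trimethylsilyloxy)-2,3-dihydro-4H-chromen-4-one | C=C(C)[C@H](CCC(C)(C)O[Si](CC)(CC)CC)Cc1c(O[Si](C)(C)C)cc(OC)c2c1O[C@H](c1ccc(O[Si](C(C)C)(C(C)C)C(C)C)cc1OC)CC2=O | intermediate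
23 | (2S)-7-hydroxy-5-methoxy-2-[2-methoxy-4-(triisopropylsilyloxy)phenyl]-8-[(2R)-5-methyl-2-(prop-1-en-2-yl)-5-(triethylsilyloxy)hexyl]-2,3-dihydro-4H-chromen-4-one | C=C(C)[C@H](CCC(C)(C)O[Si](CC)(CC)CC)Cc1c(O)cc(OC)c2c1O[C@H](c1ccc(O[Si](C(C)C)(C(C)C)C(C)C)cc1OC)CC2=O | intermediate
24 | (2S)-7-hydroxy-8-[(2R)-5-hydroxy-5-methyl-2-(prop-1-en-2-yl)hexyl]-2-(4-hydroxy-2-methoxyphenyl)-5-methoxy-2,3-dihydro-4H-chromen-4-one | C=C(C)[C@H](CCC(C)(C)O)Cc1c(O)cc(OC)c2c1O[C@H](c1ccc(O)cc1OC)CC2=O | target

## Step count and risks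

Total: 14 steps. Longest linear sequence: 10 steps (steps 1–8, 13, 14).

**Step 13 (proposed new method).** The push–pull C5=C6 bond may react too slowly, so that the diene decomposes or the reaction stops after conjugate addition. A ketone freed early at C7 could also expel O1 by β-elimination and open ring C, and the sulfenic acid could add to the excess diene or the isopropenyl group.
Fallback with known reaction types, setting out from pyranone 17 and diene 12 and rejoining at 23: the sulfur is left out and ring A is closed by the Lewis-acid-mediated stepwise form of the cycloaddition that is established for enones and for 2,3-dihydro-4H-pyran-4-ones as Michael acceptors. With TMSOTf (10 mol %) in CH2Cl2 at −78 °C, Mukaiyama–Michael addition of 12 to C6 of 17 and closure of the resulting silyl enol ether onto the dimethoxycarbenium ion, followed by PPTS/MeOH, should give the methoxy enone (2S)-5-methoxy-2-[2-methoxy-4-(triisopropylsilyloxy)phenyl]-8-[(2R)-5-methyl-2-(prop-1-en-2-yl)-5-(triethylsilyloxy)hexyl]-2,3,8,8a-tetrahydro-4H-chromene-4,7(4aH)-dione F1. F1 is then dehydrogenated with DDQ in dioxane to phenol 23. The price is one more step and a Lewis acid next to the ionisable O1–C2 bond.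

**Step 10.** The electron-rich, ortho-substituted aldehyde may turn over slowly on the titanium catalyst, and an uncatalysed background reaction would erode the enantiomeric purity at C2.
Fallback setting out from aldehyde 14 and rejoining at 17: asymmetric allylboration with (−)-Ipc2B(allyl) (Et2O, −78 °C; NaOH/H2O2) is expected to give (1S)-1-[2-methoxy-4-(triisopropylsilyloxy)phenyl]but-3-en-1-ol F2. Wacker oxidation (PdCl2, CuCl, O2, DMF/H2O) then gives (4S)-4-hydroxy-4-[2-methoxy-4-(triisopropylsilyloxy)phenyl]butan-2-one F3. Condensation with Me2NCH(OMe)2 (toluene, 60 °C) gives (1E,5S)-1-(dimethylamino)-5-hydroxy-5-[2-methoxy-4-(triisopropylsilyloxy)phenyl]pent-1-en-3-one F4, which closes to 17 with TFA in CH2Cl2 by oxa-Michael addition and loss of dimethylamine.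

**Step 11.** The sulfenyl chloride may attack the electron-rich aryl ring, or the HCl released may ionise the benzylic O1–C2 bond before the amine is added.
Fallback setting out from 17 and rejoining at 18: α-iodination of the enone (I2, pyridine, CH2Cl2, 0 °C) should give (2S)-5-iodo-2-[2-methoxy-4-(triisopropylsilyloxy)phenyl]-2,3-dihydro-4H-pyran-4-one F5. F5 is then coupled with thiophenol under palladium catalysis (PhSH, Pd2(dba)3, Xantphos, iPr2NEt, dioxane, 80 °C) to give sulfide 18.

## Further compounds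

F1 | step 13 | (2S)-5-methoxy-2-[2-methoxy-4-(triisopropylsilyloxy)phenyl]-8-[(2R)-5-methyl-2-(prop-1-en-2-yl)-5-(triethylsilyloxy)hexyl]-2,3,8,8a-tetrahydro-4H-chromene-4,7(4aH)-dione | C=C(C)[C@H](CCC(C)(C)O[Si](CC)(CC)CC)CC1C(=O)C=C(OC)C2C1O[C@H](c1ccc(O[Si](C(C)C)(C(C)C)C(C)C)cc1OC)CC2=O
F2 | step 10 | (1S)-1-[2-methoxy-4-(triisopropylsilyloxy)phenyl]but-3-en-1-ol | C=CC[C@H](O)c1ccc(O[Si](C(C)C)(C(C)C)C(C)C)cc1OC
F3 | step 10 | (4S)-4-hydroxy-4-[2-methoxy-4-(triisopropylsilyloxy)phenyl]butan-2-one | CC(=O)C[C@H](O)c1ccc(O[Si](C(C)C)(C(C)C)C(C)C)cc1OC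
F4 | step 10 | (1E,5S)-1-(dimethylamino)-5-hydroxy-5-[2-methoxy-4-(triisopropylsilyloxy)phenyl]pent-1-en-3-one | CN(C)/C=C/C(=O)C[C@H](O)c1ccc(O[Si](C(C)C)(C(C)C)C(C)C)cc1OC
F5 | step 11 | (2S)-5-iodo-2-[2-methoxy-4-(triisopropylsilyloxy)phenyl]-2,3-dihydro-4H-pyran-4-one | O=C1C(I)=CO[C@H](c2ccc(O[Si](C(C)C)(C(C)C)C(C)C)cc2OC)C1
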